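**Plan**

1. Retrosynthesis: the ten phenols are masked as methyl ethers and the stilbene is cut at its aryl–vinyl bond (Heck). Then the three C3–aryl bonds are cut: C3 of unit A to C4 of unit B, C3 of unit B to C4 of unit C, and C3 of unit C to the 3,5-dioxygenated phenyl ring (units A, B, C = styryl-bearing, central and terminal dihydrobenzofuran).
2. This reveals one building block three times, 4-bromo-6-methoxy-2-(4-methoxyphenyl)-2,3-dihydrobenzofuran-3-carboxylic acid: twice in the 2R form (units A and C) and once in the 2S form (unit B).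
3. Each block is cut at O1–C7a and C2–C3. C2–C3 comes from rhodium-carbene insertion of diazo ester 3 into the benzylic C–H of silyl ether 5; the furan ring is then closed at O1–C7a by hydroxyl-directed C–H palladation. This works because the C2 hydroxyl and C7a are 1,5-related (O–C2–C3–C3a–C7a, six-membered palladacycle) and C7a–H is the only free ortho C–H of the aryl ring on C3; the other ortho carbon (C4) carries the bromine kept for the inter-unit bond.
4. Forward order: unit C is arylated at C3, unit B is joined through its C3 to C4 of unit C, then unit A through its C3 to C4 of unit B, each by decarboxylative arylation; Heck reaction and demethylation finish the route.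
5. Stereochemistry: C2 of each unit comes from the hand of the rhodium catalyst; C3 of each unit comes from capture of the planar C3 radical anti to the C2 aryl group (trans); the relation between units is fixed because each unit enters as a single enantiomer.

Key step: step 6

Assumption: the route is written for the enantiomer of Rh2(PTAD)4, dirhodium tetrakis[(1-adamantyl)(N-phthalimido)acetate], that gives the drawn configuration in the benzylic C–H insertion of step 4, and for the mirror-image catalyst in step 9.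

**Route**

Step 1
Reactants: 1 2-(2-bromo-4-methoxyphenyl)acetic acid
Product: 2 methyl 2-(2-bromo-4-methoxyphenyl)acetate
Conditions: MeOH, H2SO4 (cat.), reflux
Reagents that add atoms: methanol, CO
Why: Fischer esterification of an unhindered arylacetic acid; no stereocentre is involved.

Step 2
Reactants: 2 methyl 2-(2-bromo-4-methoxyphenyl)acetate
Product: 3 methyl 2-(2-bromo-4-methoxyphenyl)-2-diazoacetate
Conditions: p-ABSA, DBU, MeCN, 0 °C to rt
Reagents that add atoms: 4-acetamidobenzenesulfonyl azide (p-ABSA), CC(=O)Nc1ccc(cc1)S(=O)(=O)N=[N+]=[N-]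
Why: Regitz diazo transfer: DBU forms the aryl-stabilised ester enolate, which attacks the terminal nitrogen of the sulfonyl azide and expels the sulfonamide.

Step 3
Reactants: 4 (4-methoxyphenyl)methanol
Product: 5 tert-butyl[(4-methoxyphenyl)methoxy]dimethylsilane
Conditions: TBSCl, imidazole, DMF, rt
Reagents that add atoms: tert-butyldimethylsilyl chloride (TBSCl), CC(C)(C)[Si](C)(C)Cl
Why: Silylation of a primary alcohol under Corey conditions gives the ether whose benzylic C–H bonds are the insertion site of steps 4 and 9.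

Step 4
Reactants: 3 methyl 2-(2-bromo-4-methoxyphenyl)-2-diazoacetate; 5 tert-butyl[(4-methoxyphenyl)methoxy]dimethylsilane
Product: 6 methyl (2S,3S)-2-(2-bromo-4-methoxyphenyl)-3-[(tert-butyldimethylsilyl)oxy]-3-(4-methoxyphenyl)propanoate
Conditions: Rh2(PTAD)4 (1 mol %, whichever enantiomer leads to the 2S,3S series), 5 (2 equiv), 2,2-dimethylbutane, reflux, slow addition of 3
Reagents that add atoms: none
Why: Davies-type intermolecular C–H insertion of a donor/acceptor rhodium carbene into the benzylic C–H bond of 5, which is activated by the silyloxy oxygen and the para-methoxyphenyl ring; the chiral carboxylate ligands of Rh2(PTAD)4, a catalyst that tolerates ortho-substituted aryldiazoacetates, should set the carbinol centre C3 as S (the future C2 of unit B) and, through the concerted three-centre transition state, the syn (2S,3S) relation.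

Step 5
Reactants: 6 methyl (2S,3S)-2-(2-bromo-4-methoxyphenyl)-3-[(tert-butyldimethylsilyl)oxy]-3-(4-methoxyphenyl)propanoate
Product: 7 methyl (2S,3S)-2-(2-bromo-4-methoxyphenyl)-3-hydroxy-3-(4-methoxyphenyl)propanoate
Conditions: TBAF, AcOH, THF, 0 °C to rt
Reagents that add atoms: none
Why: Fluoride-induced cleavage of the silyl ether, buffered with acetic acid so that the β-hydroxy ester meets no free alkoxide and should undergo neither retro-aldol cleavage nor epimerisation; both stereocentres are untouched.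

Step 6
Reactants: 7 methyl (2S,3S)-2-(2-bromo-4-methoxyphenyl)-3-hydroxy-3-(4-methoxyphenyl)propanoate
Product: 8 methyl (2S,3S)-4-bromo-6-methoxy-2-(4-methoxyphenyl)-2,3-dihydrobenzofuran-3-carboxylate (trans)
Conditions: Pd(OAc)2 (10 mol %), PhI(OAc)2 (1.5 equiv), Li2CO3 (1.5 equiv), C6F6, 100 °C
Reagents that add atoms: none
Why: The hydroxyl of 7 binds Pd(OAc)2 as an alkoxide and directs carboxylate-assisted (concerted metalation–deprotonation) cleavage of the C7a–H bond to give a six-membered oxapalladacycle of divalent palladium; PhI(OAc)2 oxidises it to tetravalent palladium and C–O reductive elimination forms the O1–C7a bond. The closest known reaction type is the hydroxyl-directed C–H activation/C–O cyclisation of 2-arylethanols to dihydrobenzofurans, including secondary benzylic β-hydroxy α-aryl esters obtained by carbene C–H insertion. The dihydrofuran ring is closed in the reductive elimination, a five-membered ring formed by contraction of the six-membered palladacycle (formally a 5-exo attack of oxygen on the aryl carbon). No stereocentre is created: the C–O bond at C2 is not broken, so C2 keeps the S configuration set in step 4, and C3 keeps its trans relation (it is in any case renewed in step 15). Site selectivity is needed and is secured by the substitution pattern, since C4 is blocked by bromine and C7a–H is the only ortho C–H of the ring on C3, while activation of the anisyl ring on C2 would require a four-membered ring closure. Chemoselectivity over oxidation of the secondary alcohol to the ketone and over the C–Br bond should follow from the mild carbonate base and from the absence of zerovalent palladium under the oxidising conditions.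

Step 7
Reactants: 8 methyl (2S,3S)-4-bromo-6-methoxy-2-(4-methoxyphenyl)-2,3-dihydrobenzofuran-3-carboxylate
Product: 9 (2S,3S)-4-bromo-6-methoxy-2-(4-methoxyphenyl)-2,3-dihydrobenzofuran-3-carboxylic acid
Conditions: Me3SnOH (5 equiv), 1,2-dichloroethane, 80 °C; dilute aq. HCl wash
Reagents that add atoms: trimethyltin hydroxide, C[Sn](C)(C)O
Why: Ester cleavage with Me3SnOH proceeds at neutral pH, so the enolisable C3–H is not removed and neither epimerisation nor E1cB opening of the aryl ether at C2 should occur.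

Step 8
Reactants: 9 (2S,3S)-4-bromo-6-methoxy-2-(4-methoxyphenyl)-2,3-dihydrobenzofuran-3-carboxylic acid
Product: 10 1,3-dioxoisoindolin-2-yl (2S,3S)-4-bromo-6-methoxy-2-(4-methoxyphenyl)-2,3-dihydrobenzofuran-3-carboxylate
Conditions: N-hydroxyphthalimide, DIC, DMAP (5 mol %), CH2Cl2, 0 °C to rt
Reagents that add atoms: N-hydroxyphthalimide, O=C1c2ccccc2C(=O)N1O
Why: Steglich-type carbodiimide esterification should give the redox-active ester without touching C2.

Step 9
Reactants: 3 methyl 2-(2-bromo-4-methoxyphenyl)-2-diazoacetate; 5 tert-butyl[(4-methoxyphenyl)methoxy]dimethylsilane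
Product: 11 methyl (2R,3R)-2-(2-bromo-4-methoxyphenyl)-3-[(tert-butyldimethylsilyl)oxy]-3-(4-methoxyphenyl)propanoate
Conditions: Rh2(PTAD)4 (1 mol %, whichever enantiomer leads to the 2R,3R series), 5 (2 equiv), 2,2-dimethylbutane, reflux, slow addition of 3
Reagents that add atoms: none
Why: The same Davies-type carbene C–H insertion as in step 4 with the mirror-image catalyst, which should set the carbinol centre as R (the future C2 of units A and C) and the syn (2R,3R) relation.

Step 10
Reactants: 11 methyl (2R,3R)-2-(2-bromo-4-methoxyphenyl)-3-[(tert-butyldimethylsilyl)oxy]-3-(4-methoxyphenyl)propanoate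
Product: 12 methyl (2R,3R)-2-(2-bromo-4-methoxyphenyl)-3-hydroxy-3-(4-methoxyphenyl)propanoate
Conditions: TBAF, AcOH, THF, 0 °C to rt
Reagents that add atoms: none
Why: Buffered fluoride cleavage of the silyl ether as in step 5; both stereocentres are untouched.

Step 11
Reactants: 12 methyl (2R,3R)-2-(2-bromo-4-methoxyphenyl)-3-hydroxy-3-(4-methoxyphenyl)propanoate
Product: 13 methyl (2R,3R)-4-bromo-6-methoxy-2-(4-methoxyphenyl)-2,3-dihydrobenzofuran-3-carboxylate (trans)
Conditions: Pd(OAc)2 (10 mol %), PhI(OAc)2 (1.5 equiv), Li2CO3 (1.5 equiv), C6F6, 100 °C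
Reagents that add atoms: none
Why: Hydroxyl-directed C–H palladation at the only free ortho C–H (C7a) and C–O reductive elimination from tetravalent palladium, as in step 6, should close the dihydrofuran ring of the outer units with retention at C2 (R).

Step 12
Reactants: 13 methyl (2R,3R)-4-bromo-6-methoxy-2-(4-methoxyphenyl)-2,3-dihydrobenzofuran-3-carboxylate
Product: 14 (2R,3R)-4-bromo-6-methoxy-2-(4-methoxyphenyl)-2,3-dihydrobenzofuran-3-carboxylic acid
Conditions: Me3SnOH (5 equiv), 1,2-dichloroethane, 80 °C; dilute aq. HCl wash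
Reagents that add atoms: trimethyltin hydroxide, C[Sn](C)(C)O
Why: Neutral tin hydroxide ester cleavage as in step 7, which should avoid enolisation at C3 and opening of the aryl ether at C2.

Step 13
Reactants: 14 (2R,3R)-4-bromo-6-methoxy-2-(4-methoxyphenyl)-2,3-dihydrobenzofuran-3-carboxylic acid
Product: 15 1,3-dioxoisoindolin-2-yl (2R,3R)-4-bromo-6-methoxy-2-(4-methoxyphenyl)-2,3-dihydrobenzofuran-3-carboxylate
Conditions: N-hydroxyphthalimide, DIC, DMAP (5 mol %), CH2Cl2, 0 °C to rt
Reagents that add atoms: N-hydroxyphthalimide, O=C1c2ccccc2C(=O)N1O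
Why: Steglich-type carbodiimide esterification as in step 8 gives the redox-active ester used in steps 14 and 16.

Step 14
Reactants: 15 1,3-dioxoisoindolin-2-yl (2R,3R)-4-bromo-6-methoxy-2-(4-methoxyphenyl)-2,3-dihydrobenzofuran-3-carboxylate; 16 (3,5-dimethoxyphenyl)magnesium chloride (THF solution)
Product: 18 (2R,3R)-4-bromo-3-(3,5-dimethoxyphenyl)-6-methoxy-2-(4-methoxyphenyl)-2,3-dihydrobenzofuran (unit C bromide), via (3,5-dimethoxyphenyl)zinc chloride 17 (not isolated)
Conditions: 16, ZnCl2, THF, 0 °C; then 15, Fe(acac)3 (20 mol %), dppBz [1,2-bis(diphenylphosphino)benzene] (24 mol %), THF/toluene, 0 °C to rt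
Reagents that add atoms: none
Why: Iron-catalysed decarboxylative Negishi-type arylation of a redox-active ester: single-electron reduction of the phthalimide ester releases CO2 and a planar benzylic radical at C3, which the aryl–iron species should capture on the face anti to the C2 4-methoxyphenyl group, setting C3 as R (trans) under control of C2, while the aryl C–Br bond is inert to the iron–bisphosphine catalyst.

Step 15
Reactants: 18 (2R,3R)-4-bromo-3-(3,5-dimethoxyphenyl)-6-methoxy-2-(4-methoxyphenyl)-2,3-dihydrobenzofuran; 10 1,3-dioxoisoindolin-2-yl (2S,3S)-4-bromo-6-methoxy-2-(4-methoxyphenyl)-2,3-dihydrobenzofuran-3-carboxylate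
Product: 21 (2R,3R)-4-[(2S,3S)-4-bromo-6-methoxy-2-(4-methoxyphenyl)-2,3-dihydrobenzofuran-3-yl]-3-(3,5-dimethoxyphenyl)-6-methoxy-2-(4-methoxyphenyl)-2,3-dihydrobenzofuran (B–C dimer bromide), via unit C aryllithium 19 (not isolated), via unit C arylzinc chloride 20 (not isolated)
Conditions: 18, n-BuLi, THF, −78 °C; ZnCl2, −78 °C to 0 °C; then 10 (1.5 equiv), Fe(acac)3 (20 mol %), dppBz (24 mol %), THF/toluene, rt
Reagents that add atoms: none
Why: Bromine–lithium exchange and transmetalation give the arylzinc at C4 of unit C, and the same iron-catalysed decarboxylative arylation joins it to the C3 radical of unit B; capture anti to the C2 aryl group of unit B should set C3 as S (trans), and because both partners are single enantiomers only one diastereomer of the dimer can arise.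

Step 16
Reactants: 21 B–C dimer bromide; 15 1,3-dioxoisoindolin-2-yl (2R,3R)-4-bromo-6-methoxy-2-(4-methoxyphenyl)-2,3-dihydrobenzofuran-3-carboxylate
Product: 24 (2R,3R)-4-{(2S,3S)-4-[(2R,3R)-4-bromo-6-methoxy-2-(4-methoxyphenyl)-2,3-dihydrobenzofuran-3-yl]-6-methoxy-2-(4-methoxyphenyl)-2,3-dihydrobenzofuran-3-yl}-3-(3,5-dimethoxyphenyl)-6-methoxy-2-(4-methoxyphenyl)-2,3-dihydrobenzofuran (A–B–C trimer bromide), via B–C aryllithium 22 (not isolated), via B–C arylzinc chloride 23 (not isolated)
Conditions: 21, n-BuLi, THF, −78 °C; ZnCl2, −78 °C to 0 °C; then 15 (2 equiv), Fe(acac)3 (20 mol %), dppBz (24 mol %), THF/toluene, rt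
Reagents that add atoms: none
Why: The same exchange, transmetalation and iron-catalysed decarboxylative arylation join C4 of unit B to the C3 radical of unit A, whose capture anti to its C2 aryl group should set C3 of unit A as R (trans); the C4–Br bond of unit A is inert to the iron catalyst and is kept for step 17.

Step 17
Reactants: 24 A–B–C trimer bromide; 25 4-ethenyl-1,2-dimethoxybenzene (3,4-dimethoxystyrene)
Product: 26 decamethyl ether of the target, (2R,3R)-4-{(2S,3S)-4-[(2R,3R)-4-[(E)-2-(3,4-dimethoxyphenyl)ethenyl]-6-methoxy-2-(4-methoxyphenyl)-2,3-dihydrobenzofuran-3-yl]-6-methoxy-2-(4-methoxyphenyl)-2,3-dihydrobenzofuran-3-yl}-3-(3,5-dimethoxyphenyl)-6-methoxy-2-(4-methoxyphenyl)-2,3-dihydrobenzofuran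
Conditions: Pd[P(t-Bu)3]2 (5 mol %), Cy2NMe (1.5 equiv), 25 (2 equiv), 1,4-dioxane, 90 °C
Reagents that add atoms: none
Why: Mizoroki–Heck reaction: the bulky electron-rich phosphine lets zerovalent palladium insert into the hindered electron-rich C4–Br bond of unit A, migratory insertion occurs at the terminal alkene carbon and syn β-hydride elimination gives the E stilbene; no stereocentre is touched.

Step 18
Reactants: 26 decamethyl ether of the target
Product: 27 CNP0099535.1, (2R,3R)-4-{(2S,3S)-4-[(2R,3R)-4-[(E)-2-(3,4-dihydroxyphenyl)ethenyl]-6-hydroxy-2-(4-hydroxyphenyl)-2,3-dihydrobenzofuran-3-yl]-6-hydroxy-2-(4-hydroxyphenyl)-2,3-dihydrobenzofuran-3-yl}-3-(3,5-dihydroxyphenyl)-2-(4-hydroxyphenyl)-2,3-dihydrobenzofuran-6-ol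
Conditions: BBr3 (30 equiv), CH2Cl2, −78 °C to rt; MeOH, then H2O
Reagents that add atoms: none
Why: Lewis-acid cleavage of aryl methyl ethers with BBr3 (bromide attack on the methyl group of each boron-complexed ether) should free all ten phenols; at low temperature the benzylic C2–O bonds should survive, and any reversible opening at C2 would reclose to the trans isomer dictated by the untouched C3 centres.

**Compound list**

1 | 2-(2-bromo-4-methoxyphenyl)acetic acid | COc1ccc(CC(=O)O)c(Br)c1 | starting material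
2 | methyl 2-(2-bromo-4-methoxyphenyl)acetate | COc1ccc(CC(=O)OC)c(Br)c1 | intermediate
3 | methyl 2-(2-bromo-4-methoxyphenyl)-2-diazoacetate | COc1ccc(C(=[N+]=[N-])C(=O)OC)c(Br)c1 | intermediate
4 | (4-methoxyphenyl)methanol | COc1ccc(CO)cc1 | starting material
5 | tert-butyl[(4-methoxyphenyl)methoxy]dimethylsilane | COc1ccc(CO[Si](C)(C)C(C)(C)C)cc1 | intermediate
6 | methyl (2S,3S)-2-(2-bromo-4-methoxyphenyl)-3-[(tert-butyldimethylsilyl)oxy]-3-(4-methoxyphenyl)propanoate | Brc1cc(OC)ccc1[C@H](C(=O)OC)[C@@H](c1ccc(OC)cc1)O[Si](C)(C)C(C)(C)C | intermediate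
7 | methyl (2S,3S)-2-(2-bromo-4-methoxyphenyl)-3-hydroxy-3-(4-methoxyphenyl)propanoate | Brc1cc(OC)ccc1[C@H](C(=O)OC)[C@@H](c1ccc(OC)cc1)O | intermediate
8 | methyl (2S,3S)-4-bromo-6-methoxy-2-(4-methoxyphenyl)-2,3-dihydrobenzofuran-3-carboxylate | Brc1cc(OC)cc2c1[C@H](C(=O)OC)[C@@H](c1ccc(OC)cc1)O2 | intermediate
9 | (2S,3S)-4-bromo-6-methoxy-2-(4-methoxyphenyl)-2,3-dihydrobenzofuran-3-carboxylic acid | Brc1cc(OC)cc2c1[C@H](C(=O)O)[C@@H](c1ccc(OC)cc1)O2 | intermediate
10 | 1,3-dioxoisoindolin-2-yl (2S,3S)-4-bromo-6-methoxy-2-(4-methoxyphenyl)-2,3-dihydrobenzofuran-3-carboxylate | Brc1cc(OC)cc2c1[C@H](C(=O)ON1C(=O)c3ccccc3C1=O)[C@@H](c1ccc(OC)cc1)O2 | intermediate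
11 | methyl (2R,3R)-2-(2-bromo-4-methoxyphenyl)-3-[(tert-butyldimethylsilyl)oxy]-3-(4-methoxyphenyl)propanoate | Brc1cc(OC)ccc1[C@@H](C(=O)OC)[C@H](c1ccc(OC)cc1)O[Si](C)(C)C(C)(C)C | intermediate
12 | methyl (2R,3R)-2-(2-bromo-4-methoxyphenyl)-3-hydroxy-3-(4-methoxyphenyl)propanoate | Brc1cc(OC)ccc1[C@@H](C(=O)OC)[C@H](c1ccc(OC)cc1)O | intermediate
13 | methyl (2R,3R)-4-bromo-6-methoxy-2-(4-methoxyphenyl)-2,3-dihydrobenzofuran-3-carboxylate | Brc1cc(OC)cc2c1[C@@H](C(=O)OC)[C@H](c1ccc(OC)cc1)O2 | intermediate
14 | (2R,3R)-4-bromo-6-methoxy-2-(4-methoxyphenyl)-2,3-dihydrobenzofuran-3-carboxylic acid | Brc1cc(OC)cc2c1[C@@H](C(=O)O)[C@H](c1ccc(OC)cc1)O2 | intermediate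
15 | 1,3-dioxoisoindolin-2-yl (2R,3R)-4-bromo-6-methoxy-2-(4-methoxyphenyl)-2,3-dihydrobenzofuran-3-carboxylate | Brc1cc(OC)cc2c1[C@@H](C(=O)ON1C(=O)c3ccccc3C1=O)[C@H](c1ccc(OC)cc1)O2 | intermediate
16 | (3,5-dimethoxyphenyl)magnesium chloride | COc1cc(OC)cc([Mg]Cl)c1 | starting material
17 | (3,5-dimethoxyphenyl)zinc chloride | COc1cc(OC)cc([Zn]Cl)c1 | intermediate
18 | (2R,3R)-4-bromo-3-(3,5-dimethoxyphenyl)-6-methoxy-2-(4-methoxyphenyl)-2,3-dihydrobenzofuran | Brc1cc(OC)cc2c1[C@@H](c1cc(OC)cc(OC)c1)[C@H](c1ccc(OC)cc1)O2 | intermediate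
19 | [(2R,3R)-3-(3,5-dimethoxyphenyl)-6-methoxy-2-(4-methoxyphenyl)-2,3-dihydrobenzofuran-4-yl]lithium | [Li]c1cc(OC)cc2c1[C@@H](c1cc(OC)cc(OC)c1)[C@H](c1ccc(OC)cc1)O2 | intermediate
20 | chloro[(2R,3R)-3-(3,5-dimethoxyphenyl)-6-methoxy-2-(4-methoxyphenyl)-2,3-dihydrobenzofuran-4-yl]zinc | Cl[Zn]c1cc(OC)cc2c1[C@@H](c1cc(OC)cc(OC)c1)[C@H](c1ccc(OC)cc1)O2 | intermediate
21 | (2R,3R)-4-[(2S,3S)-4-bromo-6-methoxy-2-(4-methoxyphenyl)-2,3-dihydrobenzofuran-3-yl]-3-(3,5-dimethoxyphenyl)-6-methoxy-2-(4-methoxyphenyl)-2,3-dihydrobenzofuran | COc1ccc([C@H]2Oc3cc(OC)cc(Br)c3[C@@H]2c2cc(OC)cc3c2[C@@H](c2cc(OC)cc(OC)c2)[C@H](c2ccc(OC)cc2)O3)cc1 | intermediate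
22 | 4-lithio analogue of 21 (lithium on C4 of unit B) | COc1ccc([C@H]2Oc3cc(OC)cc([Li])c3[C@@H]2c2cc(OC)cc3c2[C@@H](c2cc(OC)cc(OC)c2)[C@H](c2ccc(OC)cc2)O3)cc1 | intermediate
23 | 4-(chlorozincio) analogue of 21 (zinc on C4 of unit B) | COc1ccc([C@H]2Oc3cc(OC)cc([Zn]Cl)c3[C@@H]2c2cc(OC)cc3c2[C@@H](c2cc(OC)cc(OC)c2)[C@H](c2ccc(OC)cc2)O3)cc1 | intermediate
24 | (2R,3R)-4-{(2S,3S)-4-[(2R,3R)-4-bromo-6-methoxy-2-(4-methoxyphenyl)-2,3-dihydrobenzofuran-3-yl]-6-methoxy-2-(4-methoxyphenyl)-2,3-dihydrobenzofuran-3-yl}-3-(3,5-dimethoxyphenyl)-6-methoxy-2-(4-methoxyphenyl)-2,3-dihydrobenzofuran | COc1ccc([C@H]2Oc3cc(OC)cc([C@@H]4c5c(Br)cc(OC)cc5O[C@H]4c4ccc(OC)cc4)c3[C@@H]2c2cc(OC)cc3c2[C@@H](c2cc(OC)cc(OC)c2)[C@H](c2ccc(OC)cc2)O3)cc1 | intermediate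
25 | 4-ethenyl-1,2-dimethoxybenzene | C=Cc1ccc(OC)c(OC)c1 | starting material
26 | decamethyl ether of the target (E stilbene, units A 2R,3R; B 2S,3S; C 2R,3R) | COc1ccc([C@H]2Oc3cc(OC)cc([C@@H]4c5c(/C=C/c6ccc(OC)c(OC)c6)cc(OC)cc5O[C@H]4c4ccc(OC)cc4)c3[C@@H]2c2cc(OC)cc3c2[C@@H](c2cc(OC)cc(OC)c2)[C@H](c2ccc(OC)cc2)O3)cc1 | intermediate
27 | CNP0099535.1 | Oc1ccc([C@H]2Oc3cc(O)cc([C@@H]4c5c(/C=C/c6ccc(O)c(O)c6)cc(O)cc5O[C@H]4c4ccc(O)cc4)c3[C@@H]2c2cc(O)cc3c2[C@@H](c2cc(O)cc(O)c2)[C@H](c2ccc(O)cc2)O3)cc1 | target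

**Step count**

Total: 18 steps. Longest linear sequence: 12 steps (1, 2, 9, 10, 11, 12, 13, 14, 15, 16, 17, 18).

**Steps most likely to fail**

Step 16. The zinc in 23 sits on C4 of unit B, directly beside C3a whose C3 carries the whole of unit C. Transfer of this aryl group to iron and the aryl–alkyl reductive elimination may therefore be slower than dimerisation or hydrogen abstraction of the benzylic radical from 15, and 23 may be protonated before it couples. The fallback changes the order of assembly, so that the C4 nucleophile of unit B is used while its C3 carries only a carboxylate. It sets out from acid 9 and ester 15. Acid 9 is treated with n-BuLi (2.1 equiv, THF, −78 °C) to give lithium (2S,3S)-4-lithio-6-methoxy-2-(4-methoxyphenyl)-2,3-dihydrobenzofuran-3-carboxylate F3. ZnCl2 converts it into lithium (2S,3S)-4-(chlorozincio)-6-methoxy-2-(4-methoxyphenyl)-2,3-dihydrobenzofuran-3-carboxylate F4. Coupling of F4 with 15 under Fe(acac)3/dppBz should give the A–B dimer acid (2S,3S)-4-[(2R,3R)-4-bromo-6-methoxy-2-(4-methoxyphenyl)-2,3-dihydrobenzofuran-3-yl]-6-methoxy-2-(4-methoxyphenyl)-2,3-dihydrobenzofuran-3-carboxylic acid F5. DIC and N-hydroxyphthalimide turn F5 into its 1,3-dioxoisoindolin-2-yl ester F6. Iron-catalysed coupling of F6 with arylzinc 20 (made from 18 through 19 as in step 15) comes back to the route at 24.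

Step 15. Transfer of the ortho-flanked aryl group of 20 from zinc to iron may be slow, which would let the radical from 10 dimerise, be reduced, or open the ring by loss of the aryloxy group at C2. The fallback is a nickel-catalysed cross-electrophile coupling in which the aryl–metal species arises by oxidative addition and not by transmetalation. It sets out from bromide 18, which is converted through aryllithium 19 (n-BuLi, THF, −78 °C) and iodine into (2R,3R)-3-(3,5-dimethoxyphenyl)-4-iodo-6-methoxy-2-(4-methoxyphenyl)-2,3-dihydrobenzofuran F2. F2 and ester 10 are then coupled with NiBr2(dme), 4,4′-di-tert-butyl-2,2′-bipyridine and zinc powder in DMA at rt; the C–I bond should add to low-valent nickel faster than the C–Br bond of 10, and the aryl–nickel species captures the C3 radical anti to the C2 aryl group. The fallback comes back to the route at 21.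

Step 4 (and its mirror image, step 9). The ortho bromine twists the aryl ring out of the carbene plane, which may lower the enantioselectivity and favour carbene dimerisation or attack on the anisyl ring and the methoxy C–H bonds of 5. The fallback makes the carbinol centre by ketone reduction and sets out from ester 2. Claisen-type acylation (LiHMDS, THF, −78 °C; 4-methoxybenzoyl chloride) gives methyl 2-(2-bromo-4-methoxyphenyl)-3-(4-methoxyphenyl)-3-oxopropanoate F1. Noyori asymmetric transfer hydrogenation with dynamic kinetic resolution, RuCl(p-cymene)[(S,S)-TsDPEN] (the catalyst hand being chosen to give the 3S carbinol), HCO2H/Et3N, should funnel the rapidly racemising F1 to hydroxy ester 7, where the fallback comes back to the route; the mirror-image catalyst gives 12. Only the carbinol centre needs to be controlled, because the neighbouring centre is renewed in the decarboxylative arylation.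

Further compounds
F1 | step 4 | methyl 2-(2-bromo-4-methoxyphenyl)-3-(4-methoxyphenyl)-3-oxopropanoate | COC(=O)C(C(=O)c1ccc(OC)cc1)c1ccc(OC)cc1Br
F2 | step 15 | (2R,3R)-3-(3,5-dimethoxyphenyl)-4-iodo-6-methoxy-2-(4-methoxyphenyl)-2,3-dihydrobenzofuran | Ic1cc(OC)cc2c1[C@@H](c1cc(OC)cc(OC)c1)[C@H](c1ccc(OC)cc1)O2
F3 | step 16 | lithium (2S,3S)-4-lithio-6-methoxy-2-(4-methoxyphenyl)-2,3-dihydrobenzofuran-3-carboxylate | [Li]c1cc(OC)cc2c1[C@H](C(=O)O[Li])[C@@H](c1ccc(OC)cc1)O2
F4 | step 16 | lithium (2S,3S)-4-(chlorozincio)-6-methoxy-2-(4-methoxyphenyl)-2,3-dihydrobenzofuran-3-carboxylate | Cl[Zn]c1cc(OC)cc2c1[C@H](C(=O)O[Li])[C@@H](c1ccc(OC)cc1)O2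
F5 | step 16 | (2S,3S)-4-[(2R,3R)-4-bromo-6-methoxy-2-(4-methoxyphenyl)-2,3-dihydrobenzofuran-3-yl]-6-methoxy-2-(4-methoxyphenyl)-2,3-dihydrobenzofuran-3-carboxylic acid | COc1ccc([C@H]2Oc3cc(OC)cc([C@@H]4c5c(Br)cc(OC)cc5O[C@H]4c4ccc(OC)cc4)c3[C@@H]2C(=O)O)cc1
F6 | step 16 | 1,3-dioxoisoindolin-2-yl (2S,3S)-4-[(2R,3R)-4-bromo-6-methoxy-2-(4-methoxyphenyl)-2,3-dihydrobenzofuran-3-yl]-6-methoxy-2-(4-methoxyphenyl)-2,3-dihydrobenzofuran-3-carboxylate | COc1ccc([C@H]2Oc3cc(OC)cc([C@@H]4c5c(Br)cc(OC)cc5O[C@H]4c4ccc(OC)cc4)c3[C@@H]2C(=O)ON2C(=O)c3ccccc3C2=O)cc1
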